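A curve that has levelled off by its last reading shows where the flask had got to by then, not where it ends.

| setting | maple | winter | autumn |
|---|---|---|---|
| free monomer | 0.050 M | 0.050 M | 0.050 M |
| protic impurity | 0.025 M | 0.0250 M | 0.0250 M |
| initiator | 0.40 mM | 0.20 mM | 0.20 mM |
| remark | run made earlier |  |  |
| time |  | 25 h | 8.0 h |

maple run (percent of the free monomer charged)

| time / h | monomer in chains / % |
|---|---|
| 0.833 | 10.8 |
| 1.50 | 17.0 |
| 2.50 | 22.9 |
| 3.00 | 24.3 |
| 4.00 | 27.3 |
| 5.00 | 28.3 |

(scatter of a reading: 0.3 percentage points)

- the average divides the monomer in chains by the number of chains begun, living and dead together
- the earlier runs do not show the number of chains; that part of a forecast is a guess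
- no earlier run changes the charge of initiator; that part of a forecast is a guess

- which of the two ends with the longer chains by the average number of monomer units in a chain (chains begun, living or dead) ("neither" if they lie within 10 %) (winter / autumn / neither)
- average number of monomer units in a chain (chains begun, living or dead) at the end, winter
- average number of monomer units in a chain (chains begun, living or dead) at the end, autumn

What separates winter from autumn? The time, 25 h against 8.0 h; their charges are the same.

What turns a share of the charge into a length (the number-average degree of polymerisation)? If each initiator begins one chain, which is a guess, the length is the share in chains times the charge ratio, the free monomer charged over the initiator charged, or the units per chain if the whole charge stood in chains: 250 for winter and for autumn.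

And in maple? There the ratio is 125, so on the same guess the reading of 28.3 % at 5.00 h means 35.4 units.

So what is really asked? Both flasks carry one ratio, so their lengths stand to each other as their shares in chains do at their two times.

Where is this weak? The last hour of maple added 1 percentage point against a scatter of 0.3 points, and the readings stop at 5.00 h. They do not show the share at 25 h.

What do you commit to? The initiator in winter and autumn is half of maple's. My own reckoning takes the maple share kept, 70.8 units, or cut in that proportion, 35.4 units. That is a range and a rule, with no winner named.

The forecast goes further than I do: neither, with 43 units for winter and 42 for autumn. Its ground for winter is “the reaction is finished”.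

    free monomer + living end → monomer in chains + living end, rate k1*[living end]*[free monomer] (k = 680 L mol⁻¹ h⁻¹)
    monomer in chains + living end → free monomer + living end, rate k2*[living end] as long as [monomer in chains] is above zero (k = 14.0 h⁻¹)
    free monomer + initiator → living end + monomer in chains (k = 550 L mol⁻¹ h⁻¹)
    free monomer → decomposition product (k = 2.70 × 10⁻⁴ h⁻¹)
    protic impurity + free monomer → quenched substrate (k = 5.40 L mol⁻¹ h⁻¹)

The flask gives autumn, with 34.9 units in winter and 52.3 in autumn. Monomer in chains stands at 20.9 % in autumn at 8.00 h but at 14.0 % in winter at 25.0 h, a lower share at the later time. Times the ratio of 250, those shares give 52.2 and 35.0 units.

The neighbour that is winter with 0.20 M of free monomer has a ratio of 1000, so its 74.5 % in chains at 25.0 h gives 745 units. The computed result is 745.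

(All runs were computed for substances that don't exist.)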